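**Plan**

Locants follow daucane: C1 (quaternary, CH3), C2, C3, C4 (carbinol, isopropyl), C5 (ring-fusion CH), C6 (CH–O), C7 (=CH), C8 (=C–CH3), C9 (C=O), C10 (CH2); ring A is the cyclopentane C1–C5, ring B the cycloheptenone.
Retrosynthesis cuts, in order: the C6–O acyl bond; C6–C7 together with C8–C9 (ring B); the C4–isopropyl bond; C5–C6 together with C1–C10.
Enabling feature: in ring B the segment O–C6H–C7H=C8(CH3)–C9(=O) is a cis-2-ene-1,4-dioxygenated unit whose ends sit on the trans C5 and C1 arms of ring A. It is the retron of a nitroalkene stitched between an acyl anion (C9) and a formyl carbon (C6) with nitrite as leaving group, so (E)-1-nitropropene serves as a propyne equivalent in a formal (5+2) annulation.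
Forward: ring A is present from the start (3-methylcyclopentenone) and receives the C6 and C10–C9 arms in one radical cascade; ring B is closed in step 11; the p-coumarate is attached last.
Stereochemistry: a catalytic ketone reduction sets a carbinol at C4; the silicon tether relays it to C5 and C1 (trans ring junction); the C4 carbinol is then rebuilt by isopropyl addition anti to C6; C6 is set during ring closure.

Key step: step 11

Remark: (E)-1-nitroprop-1-ene is taken as a purchasable reagent; the C4 hydroxyl is left free from step 8 onward because it cannot lactolize with either formyl group (a four-membered ring to C6, a trans-disposed arm to C9).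

Step 1
Reactants: 1 3-methylcyclopent-2-en-1-one
Product: 2 (S)-3-methylcyclopent-2-en-1-ol
Conditions: (R)-tetrahydro-1-methyl-3,3-diphenyl-1H,3H-pyrrolo[1,2-c][1,3,2]oxazaborole (10 mol%), BH3·SMe2, THF, −20 °C
Reagents that add atoms: none
Why: Corey–Bakshi–Shibata reduction should deliver hydride to one ketone face, the alkene flank acting as the large group in the oxazaborolidine–borane complex, which sets the carbinol (future C4) as S.

Step 2
Reactants: 2 (S)-3-methylcyclopent-2-en-1-ol
Product: 3 (S)-(bromomethyl)dimethyl[(3-methylcyclopent-2-en-1-yl)oxy]silane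
Conditions: BrCH2SiMe2Cl, Et3N, 4-(dimethylamino)pyridine (cat.), CH2Cl2, 0 °C
Reagents that add atoms: (bromomethyl)chlorodimethylsilane C[Si](C)(Cl)CBr
Why: O-silylation of the allylic alcohol installs the α-bromosilane radical tether (its CH2 becomes C6) without touching the stereocenter.

Step 3
Reactants: 3 (S)-(bromomethyl)dimethyl[(3-methylcyclopent-2-en-1-yl)oxy]silane
Product: 4 (3aR,4R,6aS)-2,2,4-trimethyl-4-(prop-2-en-1-yl)hexahydro-2H-cyclopenta[d][1,2]oxasilole
Conditions: Bu3SnCH2CH=CH2 (3 equiv), 2,2'-azobis(isobutyronitrile) (cat., in portions), PhH, 80 °C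
Reagents that add atoms: allyltributylstannane C=CC[Sn](CCCC)(CCCC)CCCC
Why: Silicon-tethered 5-exo-trig radical cyclization should deliver the CH2 to C5 on the face of the C4–O tether (cis-fused oxasilolane, C6 cis to O4), and Keck allyl transfer should trap the tertiary C1 radical on the convex face anti to the new ring, so that C10 ends trans to C6 and the C1 methyl cis to it.

Step 4
Reactants: 4 (3aR,4R,6aS)-2,2,4-trimethyl-4-(prop-2-en-1-yl)hexahydro-2H-cyclopenta[d][1,2]oxasilole
Product: 5 (1S,2S,3R)-2-(hydroxymethyl)-3-methyl-3-(prop-2-en-1-yl)cyclopentan-1-ol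
Conditions: KF, KHCO3, 30% H2O2, THF–MeOH, rt
Reagents that add atoms: hydrogen peroxide OO
Why: Tamao–Fleming oxidation converts the C6–Si bond into C6–OH with retention and frees the C4 hydroxyl, leaving all stereocenters unchanged.

Step 5
Reactants: 5 (1S,2S,3R)-2-(hydroxymethyl)-3-methyl-3-(prop-2-en-1-yl)cyclopentan-1-ol
Product: 6 (1S,2S,3R)-2-({[tert-butyl(dimethyl)silyl]oxy}methyl)-3-methyl-3-(prop-2-en-1-yl)cyclopentan-1-ol
Conditions: t-BuMe2SiCl (1.05 equiv), imidazole, CH2Cl2, 0 °C
Reagents that add atoms: tert-butyldimethylsilyl chloride CC(C)(C)[Si](C)(C)Cl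
Why: Selective silylation of the primary hydroxyl over the hindered secondary one is a standard steric differentiation and leaves the C4 carbinol free for oxidation.

Step 6
Reactants: 6 (1S,2S,3R)-2-({[tert-butyl(dimethyl)silyl]oxy}methyl)-3-methyl-3-(prop-2-en-1-yl)cyclopentan-1-ol
Product: 7 (2S,3R)-2-({[tert-butyl(dimethyl)silyl]oxy}methyl)-3-methyl-3-(prop-2-en-1-yl)cyclopentan-1-one
Conditions: Dess–Martin periodinane, CH2Cl2, 0 °C to rt
Reagents that add atoms: none
Why: Dess–Martin oxidation under near-neutral conditions gives the C4 ketone, erasing the relay center while the epimerizable C5 center next to it should be preserved.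

Step 7
Reactants: 7 (2S,3R)-2-({[tert-butyl(dimethyl)silyl]oxy}methyl)-3-methyl-3-(prop-2-en-1-yl)cyclopentan-1-one
Product: 8 (1R,2S,3R)-2-({[tert-butyl(dimethyl)silyl]oxy}methyl)-3-methyl-1-(propan-2-yl)-3-(prop-2-en-1-yl)cyclopentan-1-ol
Conditions: i-PrMgCl, CeCl3, THF, −78 to 0 °C
Reagents that add atoms: isopropylmagnesium chloride CC(C)[Mg]Cl
Why: Organocerium 1,2-addition (weakly basic, so enolization and β-hydride reduction are suppressed) should occur on the ketone face anti to the adjacent C5 silyloxymethyl group, placing isopropyl trans and the new C4 hydroxyl cis to C6 (C4 R).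

Step 8
Reactants: 8 (1R,2S,3R)-2-({[tert-butyl(dimethyl)silyl]oxy}methyl)-3-methyl-1-(propan-2-yl)-3-(prop-2-en-1-yl)cyclopentan-1-ol
Product: 9 (1R,2S,3R)-2-(hydroxymethyl)-3-methyl-1-(propan-2-yl)-3-(prop-2-en-1-yl)cyclopentan-1-ol
Conditions: HF·pyridine, pyridine, THF, 0 °C to rt
Reagents that add atoms: none
Why: Fluoride-mediated desilylation of the primary silyl ether is routine and leaves the tertiary alcohol and the alkene untouched.

Step 9
Reactants: 9 (1R,2S,3R)-2-(hydroxymethyl)-3-methyl-1-(propan-2-yl)-3-(prop-2-en-1-yl)cyclopentan-1-ol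
Product: 10 (1R,2R,5R)-2-hydroxy-5-methyl-2-(propan-2-yl)-5-(prop-2-en-1-yl)cyclopentane-1-carbaldehyde
Conditions: 2,2,6,6-tetramethylpiperidin-1-oxyl (10 mol%), PhI(OAc)2, CH2Cl2, rt
Reagents that add atoms: none
Why: Oxoammonium (TEMPO) oxidation is selective for the primary alcohol, cannot oxidize the tertiary one, and is mild enough to keep the C5 center of the β-hydroxy aldehyde.

Step 10
Reactants: 10 (1R,2R,5R)-2-hydroxy-5-methyl-2-(propan-2-yl)-5-(prop-2-en-1-yl)cyclopentane-1-carbaldehyde
Product: 12 (1R,2R,5R)-2-hydroxy-5-methyl-5-(2-oxoethyl)-2-(propan-2-yl)cyclopentane-1-carbaldehyde, via secondary ozonide 11 (not isolated)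
Conditions: O3, CH2Cl2, −78 °C; then PPh3, −78 °C to rt; crude product used at once
Reagents that add atoms: ozone [O-][O+]=O
Why: Ozonolysis of the terminal alkene with reductive work-up shortens the allyl group to the C10–C9 formylmethyl arm under neutral conditions that do not touch the stereocenters.

Step 11
Reactants: 12 (1R,2R,5R)-2-hydroxy-5-methyl-5-(2-oxoethyl)-2-(propan-2-yl)cyclopentane-1-carbaldehyde; 13 (E)-1-nitroprop-1-ene
Product: 16 (1R,3aR,8S,8aS)-1,8-dihydroxy-3a,6-dimethyl-1-(propan-2-yl)-2,3,3a,4,8,8a-hexahydroazulen-5(1H)-one, via Stetter nitro ketone 14 (not isolated), via ring-closed nitro alcohol 15 (not isolated)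
Conditions: 13 (1.2 equiv, added slowly), 6,7-dihydro-2-(pentafluorophenyl)-5H-pyrrolo[2,1-c][1,2,4]triazol-2-ium tetrafluoroborate (20 mol%), i-Pr2NEt, t-AmOH, 0 °C to rt; then DBU (1.5 equiv), 0 °C
Reagents that add atoms: none
Why: Proposed new method: the carbene adds to the unhindered C9 formyl group, the Breslow intermediate adds to the methyl-bearing β-carbon of 13 (Stetter step, forms C8–C9), and the nitronate so released closes ring B by nitro-aldol addition of C7 to the C6 formyl group (forms C6–C7); DBU then expels nitrite from C7 by E1cB through the C9 enolate, which fixes the alkene at C7=C8 with the methyl on C8. The closest known reaction types are the carbene-catalyzed intermolecular Stetter reaction of aldehydes with nitroalkenes, the amine-mediated Michael/nitro-aldol annulation of nitroalkenes with dialdehydes, and base-induced loss of HNO2 from β-nitro ketones; here an acyl anion replaces the enamine as first nucleophile. Ring B closes in the 7-exo-trig mode onto a formyl group held five atoms away by the trans C1 and C5 arms of ring A. C6 is the only new stereocenter that survives: the formyl oxygen is hydrogen-bonded to the C4 hydroxyl so that C7 attacks the exposed face, and because the nitro-aldol is reversible the hydroxyl should settle pseudo-equatorial (H6 anti to H5), both arguments giving 6S, while the centers at C7 and C8 are erased by the elimination. The step needs chemoselection between the two formyl groups (the C6 formyl is flanked by two quaternary carbons), absence of benzoin closure (it would give a trans-fused bicyclo[3.3.0]octanone) and ring closure before nitrite loss (weak amine base first, DBU only afterwards).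

Step 12
Reactants: 17 (2E)-3-(4-hydroxyphenyl)prop-2-enoic acid (p-coumaric acid)
Product: 19 (2E)-3-{4-[(tert-butyldimethylsilyl)oxy]phenyl}prop-2-enoic acid, via bis-silylated coumarate 18 (not isolated)
Conditions: t-BuMe2SiCl (2.3 equiv), imidazole, DMF, rt; then AcOH–THF–H2O, rt
Reagents that add atoms: tert-butyldimethylsilyl chloride CC(C)(C)[Si](C)(C)Cl
Why: Exhaustive silylation followed by selective hydrolysis of the far more labile silyl ester is the standard way to mask a phenol in a hydroxycinnamic acid.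

Step 13
Reactants: 16 (1R,3aR,8S,8aS)-1,8-dihydroxy-3a,6-dimethyl-1-(propan-2-yl)-2,3,3a,4,8,8a-hexahydroazulen-5(1H)-one; 19 (2E)-3-{4-[(tert-butyldimethylsilyl)oxy]phenyl}prop-2-enoic acid
Product: 20 (1R,3aR,8S,8aS)-1-hydroxy-3a,6-dimethyl-5-oxo-1-(propan-2-yl)-1,2,3,3a,4,5,8,8a-octahydroazulen-8-yl (2E)-3-{4-[(tert-butyldimethylsilyl)oxy]phenyl}prop-2-enoate
Conditions: N,N'-dicyclohexylcarbodiimide, 4-(dimethylamino)pyridine (cat.), CH2Cl2, 0 °C to rt
Reagents that add atoms: none
Why: Steglich esterification acylates the secondary allylic C6 hydroxyl at oxygen (configuration retained) while the tertiary C4 hydroxyl is too hindered to react.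

Step 14
Reactants: 20 (1R,3aR,8S,8aS)-1-hydroxy-3a,6-dimethyl-5-oxo-1-(propan-2-yl)-1,2,3,3a,4,5,8,8a-octahydroazulen-8-yl (2E)-3-{4-[(tert-butyldimethylsilyl)oxy]phenyl}prop-2-enoate
Product: 21 (1R,3aR,8S,8aS)-1-hydroxy-3a,6-dimethyl-5-oxo-1-(propan-2-yl)-1,2,3,3a,4,5,8,8a-octahydroazulen-8-yl (2E)-3-(4-hydroxyphenyl)prop-2-enoate
Conditions: HF·pyridine, pyridine, THF, 0 °C
Reagents that add atoms: none
Why: Buffered fluoride desilylation of the aryl silyl ether is fast and should not disturb the allylic ester, the enone or the tertiary alcohol.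

**Compound list**

1 | 3-methylcyclopent-2-en-1-one | CC1=CC(=O)CC1 | starting material
2 | (S)-3-methylcyclopent-2-en-1-ol | CC1=C[C@@H](O)CC1 | intermediate
3 | (S)-(bromomethyl)dimethyl[(3-methylcyclopent-2-en-1-yl)oxy]silane | CC1=C[C@@H](O[Si](C)(C)CBr)CC1 | intermediate
4 | (3aR,4R,6aS)-2,2,4-trimethyl-4-(prop-2-en-1-yl)hexahydro-2H-cyclopenta[d][1,2]oxasilole (cis-fused; allyl trans to the ring CH2) | C3[C@@H]2[C@](C)(CC[C@@H]2O[Si]3(C)C)CC=C | intermediate
5 | (1S,2S,3R)-2-(hydroxymethyl)-3-methyl-3-(prop-2-en-1-yl)cyclopentan-1-ol | OC[C@@H]2[C@](C)(CC[C@@H]2O)CC=C | intermediate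
6 | (1S,2S,3R)-2-({[tert-butyl(dimethyl)silyl]oxy}methyl)-3-methyl-3-(prop-2-en-1-yl)cyclopentan-1-ol | CC(C)(C)[Si](C)(C)OC[C@@H]2[C@](C)(CC[C@@H]2O)CC=C | intermediate
7 | (2S,3R)-2-({[tert-butyl(dimethyl)silyl]oxy}methyl)-3-methyl-3-(prop-2-en-1-yl)cyclopentan-1-one | CC(C)(C)[Si](C)(C)OC[C@@H]2[C@](C)(CCC2=O)CC=C | intermediate
8 | (1R,2S,3R)-2-({[tert-butyl(dimethyl)silyl]oxy}methyl)-3-methyl-1-(propan-2-yl)-3-(prop-2-en-1-yl)cyclopentan-1-ol | CC(C)(C)[Si](C)(C)OC[C@@H]2[C@](C)(CC[C@@]2(O)C(C)C)CC=C | intermediate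
9 | (1R,2S,3R)-2-(hydroxymethyl)-3-methyl-1-(propan-2-yl)-3-(prop-2-en-1-yl)cyclopentan-1-ol | OC[C@@H]2[C@](C)(CC[C@@]2(O)C(C)C)CC=C | intermediate
10 | (1R,2R,5R)-2-hydroxy-5-methyl-2-(propan-2-yl)-5-(prop-2-en-1-yl)cyclopentane-1-carbaldehyde | O=C[C@@H]2[C@](C)(CC[C@@]2(O)C(C)C)CC=C | intermediate
11 | (1R,2R,5R)-2-hydroxy-5-methyl-2-(propan-2-yl)-5-(1,2,4-trioxolan-3-ylmethyl)cyclopentane-1-carbaldehyde (both epimers at the trioxolane carbon) | O=C[C@@H]2[C@](C)(CC[C@@]2(O)C(C)C)CC3OCOO3 | intermediate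
12 | (1R,2R,5R)-2-hydroxy-5-methyl-5-(2-oxoethyl)-2-(propan-2-yl)cyclopentane-1-carbaldehyde | O=C[C@@H]2[C@](C)(CC[C@@]2(O)C(C)C)CC=O | intermediate
13 | (E)-1-nitroprop-1-ene | C/C=C/[N+](=O)[O-] | starting material
14 | (1R,2R,5R)-2-hydroxy-5-methyl-5-(3-methyl-4-nitro-2-oxobutyl)-2-(propan-2-yl)cyclopentane-1-carbaldehyde (both epimers at the methyl-bearing carbon) | O=C[C@@H]2[C@](C)(CC[C@@]2(O)C(C)C)CC(=O)C(C)C[N+](=O)[O-] | intermediate
15 | (1R,3aR,8R,8aS)-1,8-dihydroxy-3a,6-dimethyl-7-nitro-1-(propan-2-yl)octahydroazulen-5(1H)-one (mixture at C6 and C7 of the azulene skeleton) | CC1C([N+](=O)[O-])[C@H](O)[C@@H]2[C@](C)(CC[C@@]2(O)C(C)C)CC1=O | intermediate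
16 | (1R,3aR,8S,8aS)-1,8-dihydroxy-3a,6-dimethyl-1-(propan-2-yl)-2,3,3a,4,8,8a-hexahydroazulen-5(1H)-one | CC1=C[C@H](O)[C@@H]2[C@](C)(CC[C@@]2(O)C(C)C)CC1=O | intermediate
17 | (2E)-3-(4-hydroxyphenyl)prop-2-enoic acid | OC(=O)/C=C/c1ccc(O)cc1 | starting material
18 | tert-butyldimethylsilyl (2E)-3-{4-[(tert-butyldimethylsilyl)oxy]phenyl}prop-2-enoate | CC(C)(C)[Si](C)(C)OC(=O)/C=C/c1ccc(O[Si](C)(C)C(C)(C)C)cc1 | intermediate
19 | (2E)-3-{4-[(tert-butyldimethylsilyl)oxy]phenyl}prop-2-enoic acid | OC(=O)/C=C/c1ccc(O[Si](C)(C)C(C)(C)C)cc1 | intermediate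
20 | (1R,3aR,8S,8aS)-1-hydroxy-3a,6-dimethyl-5-oxo-1-(propan-2-yl)-1,2,3,3a,4,5,8,8a-octahydroazulen-8-yl (2E)-3-{4-[(tert-butyldimethylsilyl)oxy]phenyl}prop-2-enoate | CC1=C[C@H](OC(=O)/C=C/c2ccc(O[Si](C)(C)C(C)(C)C)cc2)[C@@H]2[C@](C)(CC[C@@]2(O)C(C)C)CC1=O | intermediate
21 | (1R,3aR,8S,8aS)-1-hydroxy-3a,6-dimethyl-5-oxo-1-(propan-2-yl)-1,2,3,3a,4,5,8,8a-octahydroazulen-8-yl (2E)-3-(4-hydroxyphenyl)prop-2-enoate | CC1=C[C@H](OC(=O)/C=C/c2ccc(O)cc2)[C@@H]2[C@](C)(CC[C@@]2(O)C(C)C)CC1=O | target

**Step count and risks**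

Total step count: 14. Longest linear sequence: 13 (steps 1–11, 13, 14).

Steps most likely to fail:

1. Step 11 (new cascade). The carbene may be consumed by the nitroalkene, which then oligomerizes, before acyl transfer occurs. Nitrite may leave the open Stetter adduct before ring closure, giving an isopropenyl ketone that cannot cyclize. The β-hydroxy aldehyde may epimerize at C5 or undergo retro-aldol cleavage under base. The nitro-aldol may settle on the other C6 epimer. The fallback uses known chemistry only, sets out from 10 and returns at 16. 1-Propynylmagnesium bromide (THF, −78 °C; the C4 magnesium alkoxide chelates the formyl oxygen and the exposed face is attacked) would give the C6 propargylic diol F1. NaAlH2(OCH2CH2OCH3)2 followed by I2 (alkoxide-directed trans-hydroalumination, iodinolysis with retention) would give the (Z)-iodoalkene diol F2, with iodine on C8 cis to C6. Et3SiOSO2CF3 and 2,6-lutidine would give the bis(triethylsilyl) ether F3. OsO4 (cat.) with NaIO4 would cleave the terminal alkene to the iodoalkenyl aldehyde F4. CrCl2 with NiCl2 (cat.) in DMSO (Nozaki–Hiyama–Kishi closure of C8–C9) would give the cycloheptenol F5. Dess–Martin oxidation would give the bis-silylated enone F6, and HF·pyridine would return 16.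

2. Step 3. The tertiary C1 radical may be quenched by hydrogen abstraction because allyl transfer to a hindered tertiary center is slow, or the stannane may allylate the α-silyl radical before it cyclizes. The fallback sets out from 3 and returns at 5. Cyclization of 3 with Bu3SnH (slow addition) and 2,2'-azobis(isobutyronitrile) in the presence of phenyl vinyl sulfone, whose Giese capture of a tertiary radical is much faster than allyl transfer, would give the oxasilolane sulfone F7. LiN(i-Pr)2 and Me3SiCH2I would give the β-silyl sulfone F8. Bu4NF would then eliminate sulfinate and silyl fluoride to unveil the allyl group, and oxidation of the crude silicon species (KF, KHCO3, H2O2) would return 5.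

3. Step 7. The hindered ketone may be enolized toward C5 (loss of the ring-junction configuration or β-elimination of the silyloxy group), reduced by β-hydride transfer, or attacked on the wrong face. The fallback moves the isopropyl addition to the unhindered enone; it sets out from 1 and returns at 9. i-PrMgCl with CeCl3 would add 1,2 to 1 to give the racemic tertiary allylic alcohol F9. Preparative chromatography on a chiral stationary phase would give the (R)-tertiary alcohol F10. BrCH2SiMe2Cl and Et3N would give the bromomethylsilyl ether F11. The radical cyclization and allyl transfer of step 3 would give the isopropyl oxasilolane F12, and Tamao–Fleming oxidation would return 9.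

**Further compounds**

F1 | step 11 | C6 propargylic diol: 2-(1-hydroxybut-2-yn-1-yl)-3-methyl-1-(propan-2-yl)-3-(prop-2-en-1-yl)cyclopentan-1-ol | CC#C[C@H](O)[C@@H]2[C@](C)(CC[C@@]2(O)C(C)C)CC=C
F2 | step 11 | (Z)-iodoalkene diol: 2-[(2Z)-1-hydroxy-3-iodobut-2-en-1-yl]-3-methyl-1-(propan-2-yl)-3-(prop-2-en-1-yl)cyclopentan-1-ol | C/C(I)=C/[C@H](O)[C@@H]2[C@](C)(CC[C@@]2(O)C(C)C)CC=C
F3 | step 11 | bis(triethylsilyl) ether of F2 | C/C(I)=C/[C@H](O[Si](CC)(CC)CC)[C@@H]2[C@](C)(CC[C@@]2(O[Si](CC)(CC)CC)C(C)C)CC=C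
F4 | step 11 | iodoalkenyl aldehyde: 2-substituted (cyclopentyl)acetaldehyde from cleavage of the allyl group of F3 | C/C(I)=C/[C@H](O[Si](CC)(CC)CC)[C@@H]2[C@](C)(CC[C@@]2(O[Si](CC)(CC)CC)C(C)C)CC=O
F5 | step 11 | cycloheptenol: 1,8-bis(triethylsilyloxy)-3a,6-dimethyl-1-(propan-2-yl)-1,2,3,3a,4,5,8,8a-octahydroazulen-5-ol (both C5 epimers of the azulene skeleton) | CC1=C[C@H](O[Si](CC)(CC)CC)[C@@H]2[C@](C)(CC[C@@]2(O[Si](CC)(CC)CC)C(C)C)CC1O
F6 | step 11 | bis-silylated enone: 1,8-bis(triethylsilyloxy) derivative of 16 | CC1=C[C@H](O[Si](CC)(CC)CC)[C@@H]2[C@](C)(CC[C@@]2(O[Si](CC)(CC)CC)C(C)C)CC1=O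
F7 | step 3 | oxasilolane sulfone: 2,2,4-trimethyl-4-[2-(phenylsulfonyl)ethyl]hexahydro-2H-cyclopenta[d][1,2]oxasilole | C3[C@@H]2[C@](C)(CC[C@@H]2O[Si]3(C)C)CCS(=O)(=O)c1ccccc1
F8 | step 3 | β-silyl sulfone: 2,2,4-trimethyl-4-[2-(phenylsulfonyl)-3-(trimethylsilyl)propyl]hexahydro-2H-cyclopenta[d][1,2]oxasilole (both epimers at the sulfonyl carbon) | C3[C@@H]2[C@](C)(CC[C@@H]2O[Si]3(C)C)CC(C[Si](C)(C)C)S(=O)(=O)c1ccccc1
F9 | step 7 | racemic 3-methyl-1-(propan-2-yl)cyclopent-2-en-1-ol | CC1=CC(O)(C(C)C)CC1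
F10 | step 7 | (R)-3-methyl-1-(propan-2-yl)cyclopent-2-en-1-ol | CC1=C[C@](O)(C(C)C)CC1
F11 | step 7 | (R)-(bromomethyl)dimethyl{[3-methyl-1-(propan-2-yl)cyclopent-2-en-1-yl]oxy}silane | CC1=C[C@](O[Si](C)(C)CBr)(C(C)C)CC1
F12 | step 7 | isopropyl oxasilolane: 2,2,4-trimethyl-6a-(propan-2-yl)-4-(prop-2-en-1-yl)hexahydro-2H-cyclopenta[d][1,2]oxasilole | C3[C@@H]2[C@](C)(CC[C@@]2(O[Si]3(C)C)C(C)C)CC=C
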